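The ten-membered carbocycle is opened at C1–C2 (germacrane numbering). The allylic array C2–C3=C4(C15H2OH) next to this bond is treated as the trace of a 2-alkyl-2-vinyloxirane, and C1 as a carbanion held by two removable phenylsulfonyl groups. A single zerovalent-palladium-catalysed isomerisation of the seco vinyl epoxide, which already carries the trans-fused γ-lactone and all four stereocentres, should close the ring, form the C3=C4 olefin with C2 and C5 cis and release the C15 hydroxyl, with no leaving group and no added base. The precursor is assembled in five steps by two organocatalytic C–C bond formations and a substrate-controlled isoprenylation.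

Key step: step 6

Remark: germacrane numbering is used throughout (ring C1–C10; lactone C11, C12 carbonyl, C13, lactone oxygen on C6; C14 on C10; C15 on C4; acyloxy on C8). The ester is read as angelate ((Z)-2-methylbut-2-enoate) and the C3=C4 olefin as E by CIP (ring carbons C2 and C5 cis). Compound 12 may be a mixture of C4 epimers, because C4 becomes sp2 in step 6.

Step 1
Reactants: 1 (tert-butyldimethylsilyloxy)acetaldehyde; 2 (triphenylphosphoranylidene)acetaldehyde
Product: 3 (E)-4-(tert-butyldimethylsilyloxy)but-2-enal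
Conditions: toluene, 80 °C
Reagents that add atoms: none
Why: Wittig olefination with a stabilised formyl ylide should give the E-enal selectively.

Step 2
Reactants: 3 (E)-4-(tert-butyldimethylsilyloxy)but-2-enal; 4 bis(phenylsulfonyl)methane
Product: 5 (R)-3-[(tert-butyldimethylsilyloxy)methyl]-4,4-bis(phenylsulfonyl)butanal
Conditions: (R)-α,α-diphenylprolinol trimethylsilyl ether (10 mol%), toluene, rt
Reagents that add atoms: none
Why: Iminium-ion organocatalysis (asymmetric Michael addition): the soft bis-sulfonyl carbanion should add to the E-iminium ion anti to the CPh2OSiMe3 group of the (R)-catalyst, which sets C10 (R) and installs the C1 pronucleophile of the key step.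

Step 3
Reactants: 5 (R)-3-[(tert-butyldimethylsilyloxy)methyl]-4,4-bis(phenylsulfonyl)butanal; 6 methyl 4-oxobutanoate
Product: 8 TES-protected anti-aldol aldehyde, via aldol adduct 7 (not isolated)
Conditions: D-proline (20 mol%), DMF, 4 °C, slow addition of 6 (3 equiv); then imidazole, Et3SiCl, 0 °C
Reagents that add atoms: chlorotriethylsilane CC[Si](Cl)(CC)CC
Why: Enamine catalysis (direct proline cross-aldol through a hydrogen-bonded Zimmerman–Traxler-type transition state): the E-enamine of the unhindered donor 6 should add to the Si face of the β-branched acceptor 5 under D-proline control to set the anti C7/C8 pair, and silylation in the same pot traps the labile β-hydroxy aldehyde before it can lactonise.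

Step 4
Reactants: 8 TES-protected anti-aldol aldehyde; 9 2-(trimethylsilylmethyl)buta-1,3-diene
Product: 11 trans-lactone diene, via hydroxy ester 10 (not isolated)
Conditions: BF3·OEt2, CH2Cl2, −78 °C; aq NaHCO3; then PPTS (cat.), CH2Cl2, rt
Reagents that add atoms: none
Why: Hosomi–Sakurai isoprenylation through an open transition state: Felkin–Anh control by C7 and 1,3-anti induction by the C8 silyloxy group reinforce each other for Re-face attack at C6 (6R, H6/H7 trans after closure), and the γ-hydroxy methyl ester should lactonise under mild acid.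

Step 5
Reactants: 11 trans-lactone diene
Product: 12 seco vinyl epoxide
Conditions: mCPBA (1.05 equiv), NaHCO3, CH2Cl2, −20 → 0 °C
Reagents that add atoms: meta-chloroperoxybenzoic acid O=C(OO)c1cccc(Cl)c1
Why: Prilezhaev epoxidation: the more electron-rich 1,1-disubstituted C4=C15 olefin of the 2-substituted diene should react before the monosubstituted C2=C3 olefin, and the C4 configuration does not matter.

Step 6
Reactants: 12 seco vinyl epoxide
Product: 13 ten-membered bis-sulfone allylic alcohol
Conditions: Pd(PPh3)4 (10 mol%), dppe (10 mol%), THF, 65 °C, syringe-pump addition, final 0.005 M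
Reagents that add atoms: none
Why: Zerovalent palladium ionises the allylic C4–O bond of the vinyl oxirane to a zwitterionic π-allylpalladium complex spanning C2–C3–C4, its C15 alkoxide deprotonates the bis-sulfone C1–H, and the soft carbanion attacks the unsubstituted terminus C2 anti to the metal, which forms C1–C2 and returns the catalyst. The closest known reaction type is the Tsuji–Trost allylic alkylation in its vinyl-epoxide macrocyclisation form, an isomerisation under neutral conditions. The ten-membered carbocycle closes by attack at the distal allyl terminus, so that all three allyl carbons become ring members (endo with respect to the allyl unit), in preference to 8-exo attack at the quaternary C4. No stereocentre is created (C4 becomes sp2 and C1 carries two identical sulfonyl groups); the stereochemical issue is the C3=C4 geometry, which should be set by syn/anti equilibration of the π-allyl complex and by ring strain, since a ten-membered ring accommodates the olefin with C2 and C5 cis far better than its trans isomer, and open-chain 2-alkyl-2-vinyloxiranes generally favour the same geometry (hydroxymethyl trans to the new bond). The step needs attack at C2 over C4 and cyclisation over oligomerisation: the first is secured by the steric difference between a CH2 and a quaternary terminus and by the alkoxide that favours 1,4-addition, the second by slow addition at high dilution and by the trans-fused lactone, which restricts the chain between C5 and C8.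

Step 7
Reactants: 13 ten-membered bis-sulfone allylic alcohol
Product: 14 desulfonylated macrocyclic allylic alcohol
Conditions: Na(Hg) (6%), Na2HPO4, MeOH/THF, −20 → 0 °C
Reagents that add atoms: none
Why: Dissolving-metal reductive desulfonylation (two successive electron-transfer C–S cleavages with protonation) should turn the gem-bis-sulfone into the C1 methylene while the isolated olefin, the lactone and the silyl ethers survive under phosphate buffering.

Step 8
Reactants: 14 desulfonylated macrocyclic allylic alcohol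
Product: 15 fully silylated saturated lactone
Conditions: tBuMe2SiCl, imidazole, CH2Cl2, 0 °C → rt
Reagents that add atoms: tert-butyldimethylsilyl chloride CC(C)(C)[Si](C)(C)Cl
Why: Standard silylation of the only free hydroxyl, the primary allylic C15–OH.

Step 9
Reactants: 15 fully silylated saturated lactone
Product: 18 silylated α-methylene lactone, via Mannich base 16 (not isolated), via ammonium iodide 17 (not isolated)
Conditions: LiN(iPr)2, THF, −78 °C; CH2=NMe2+ I−, −78 °C → rt; MeI, MeOH, rt; aq NaHCO3, CH2Cl2
Reagents that add atoms: dimethylmethyleneiminium iodide (Eschenmoser's salt) C=[N+](C)C.[I-]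
Why: Mannich reaction of the lactone enolate followed by exhaustive methylation and E1cB (Hofmann-type) elimination is the standard α-methylenation of γ-butyrolactones, and the C11 stereocentre of the intermediates is lost on elimination.

Step 10
Reactants: 18 silylated α-methylene lactone
Product: 19 C8 alcohol
Conditions: PPTS (0.2 equiv), MeOH/CH2Cl2, 0 °C
Reagents that add atoms: none
Why: Acid-catalysed methanolysis should cleave the secondary triethylsilyl ether much faster than the two primary tert-butyldimethylsilyl ethers.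

Step 11
Reactants: 19 C8 alcohol; 20 angelic acid
Product: 22 bis-silylated angelate, via mixed anhydride 21 (not isolated)
Conditions: 20, 2,4,6-trichlorobenzoyl chloride, Et3N, toluene, rt; then 19, 75 °C
Reagents that add atoms: none
Why: Yamaguchi-type mixed-anhydride esterification without a nucleophilic amine catalyst should acylate the hindered C8 hydroxyl with retention at C8 and avoid the addition–elimination path that isomerises angelates to tiglates.

Step 12
Reactants: 22 bis-silylated angelate
Product: 23 target CNP0147777.1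
Conditions: HF·pyridine, pyridine, THF, 0 °C → rt
Reagents that add atoms: none
Why: Fluoride-mediated desilylation under buffered, non-basic conditions should free both primary alcohols and leave the α-methylene lactone and the Z-configured ester intact.

Compound list
1 | (tert-butyldimethylsilyloxy)acetaldehyde | O=CCO[Si](C)(C)C(C)(C)C | starting material
2 | (triphenylphosphoranylidene)acetaldehyde | O=CC=P(c1ccccc1)(c1ccccc1)c1ccccc1 | starting material
3 | (E)-4-(tert-butyldimethylsilyloxy)but-2-enal | O=C/C=C/CO[Si](C)(C)C(C)(C)C | intermediate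
4 | bis(phenylsulfonyl)methane | O=S(=O)(CS(=O)(=O)c1ccccc1)c1ccccc1 | starting material
5 | (R)-3-[(tert-butyldimethylsilyloxy)methyl]-4,4-bis(phenylsulfonyl)butanal (C8 aldehyde, C10 stereocentre) | O=S(=O)(c1ccccc1)C(S(=O)(=O)c1ccccc1)[C@@H](CO[Si](C)(C)C(C)(C)C)CC=O | intermediate
6 | methyl 4-oxobutanoate | COC(=O)CCC=O | starting material
7 | methyl (3R,4R,6R)-6-[(tert-butyldimethylsilyloxy)methyl]-3-formyl-4-hydroxy-7,7-bis(phenylsulfonyl)heptanoate (anti aldol adduct, formyl carbon = C6, not isolated) | O=S(=O)(c1ccccc1)C(S(=O)(=O)c1ccccc1)[C@@H](CO[Si](C)(C)C(C)(C)C)C[C@@H](O)[C@@H](CC(=O)OC)C=O | intermediate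
8 | methyl (3R,4R,6R)-6-[(tert-butyldimethylsilyloxy)methyl]-3-formyl-7,7-bis(phenylsulfonyl)-4-(triethylsilyloxy)heptanoate | O=S(=O)(c1ccccc1)C(S(=O)(=O)c1ccccc1)[C@@H](CO[Si](C)(C)C(C)(C)C)C[C@@H](O[Si](CC)(CC)CC)[C@@H](CC(=O)OC)C=O | intermediate
9 | 2-(trimethylsilylmethyl)buta-1,3-diene | C=CC(=C)C[Si](C)(C)C | starting material
10 | methyl (3S,4R,6R)-6-[(tert-butyldimethylsilyloxy)methyl]-3-[(1R)-1-hydroxy-3-methylidenepent-4-en-1-yl]-7,7-bis(phenylsulfonyl)-4-(triethylsilyloxy)heptanoate (not isolated) | O=S(=O)(c1ccccc1)C(S(=O)(=O)c1ccccc1)[C@@H](CO[Si](C)(C)C(C)(C)C)C[C@@H](O[Si](CC)(CC)CC)[C@@H](CC(=O)OC)[C@H](O)CC(=C)C=C | intermediate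
11 | (4S,5R)-4-[(1R,3R)-3-[(tert-butyldimethylsilyloxy)methyl]-4,4-bis(phenylsulfonyl)-1-(triethylsilyloxy)butyl]-5-(2-methylidenebut-3-en-1-yl)dihydrofuran-2(3H)-one (trans lactone; germacrane 6R,7S,8R,10R) | O=S(=O)(c1ccccc1)C(S(=O)(=O)c1ccccc1)[C@@H](CO[Si](C)(C)C(C)(C)C)C[C@@H](O[Si](CC)(CC)CC)[C@H]2CC(=O)O[C@@H]2CC(=C)C=C | intermediate
12 | (4S,5R)-4-[(1R,3R)-3-[(tert-butyldimethylsilyloxy)methyl]-4,4-bis(phenylsulfonyl)-1-(triethylsilyloxy)butyl]-5-[(2-ethenyloxiran-2-yl)methyl]dihydrofuran-2(3H)-one (C4 epimers) | O=S(=O)(c1ccccc1)C(S(=O)(=O)c1ccccc1)[C@@H](CO[Si](C)(C)C(C)(C)C)C[C@@H](O[Si](CC)(CC)CC)[C@H]2CC(=O)O[C@@H]2CC3(C=C)CO3 | intermediate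
13 | (3E,6R,7S,8R,10R)-14-(tert-butyldimethylsilyloxy)-15-hydroxy-1,1-bis(phenylsulfonyl)-8-(triethylsilyloxy)germacr-3-en-12,6-olide (C2 and C5 cis on C3=C4, trans-fused lactone) | C1C(=O)O[C@@H]2C/C(CO)=C\CC(S(=O)(=O)c3ccccc3)(S(=O)(=O)c3ccccc3)[C@@H](CO[Si](C)(C)C(C)(C)C)C[C@@H](O[Si](CC)(CC)CC)[C@@H]12 | intermediate
14 | (3E,6R,7S,8R,10R)-14-(tert-butyldimethylsilyloxy)-15-hydroxy-8-(triethylsilyloxy)germacr-3-en-12,6-olide | C1C(=O)O[C@@H]2C/C(CO)=C\CC[C@@H](CO[Si](C)(C)C(C)(C)C)C[C@@H](O[Si](CC)(CC)CC)[C@@H]12 | intermediate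
15 | (3E,6R,7S,8R,10R)-14,15-bis(tert-butyldimethylsilyloxy)-8-(triethylsilyloxy)germacr-3-en-12,6-olide | C1C(=O)O[C@@H]2C/C(CO[Si](C)(C)C(C)(C)C)=C\CC[C@@H](CO[Si](C)(C)C(C)(C)C)C[C@@H](O[Si](CC)(CC)CC)[C@@H]12 | intermediate
16 | 13-(dimethylamino) derivative of 15 (C11 epimers, not isolated) | CN(C)CC1C(=O)O[C@@H]2C/C(CO[Si](C)(C)C(C)(C)C)=C\CC[C@@H](CO[Si](C)(C)C(C)(C)C)C[C@@H](O[Si](CC)(CC)CC)[C@@H]12 | intermediate
17 | 13-(trimethylammonio) derivative of 15, iodide (not isolated) | [I-].C[N+](C)(C)CC1C(=O)O[C@@H]2C/C(CO[Si](C)(C)C(C)(C)C)=C\CC[C@@H](CO[Si](C)(C)C(C)(C)C)C[C@@H](O[Si](CC)(CC)CC)[C@@H]12 | intermediate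
18 | (3E,6R,7S,8R,10R)-14,15-bis(tert-butyldimethylsilyloxy)-8-(triethylsilyloxy)germacra-3,11(13)-dien-12,6-olide | C=C1C(=O)O[C@@H]2C/C(CO[Si](C)(C)C(C)(C)C)=C\CC[C@@H](CO[Si](C)(C)C(C)(C)C)C[C@@H](O[Si](CC)(CC)CC)[C@@H]12 | intermediate
19 | (3E,6R,7R,8R,10R)-14,15-bis(tert-butyldimethylsilyloxy)-8-hydroxygermacra-3,11(13)-dien-12,6-olide | C=C1C(=O)O[C@@H]2C/C(CO[Si](C)(C)C(C)(C)C)=C\CC[C@@H](CO[Si](C)(C)C(C)(C)C)C[C@@H](O)[C@@H]12 | intermediate
20 | angelic acid, (Z)-2-methylbut-2-enoic acid | C/C=C(/C)C(=O)O | starting material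
21 | angelic 2,4,6-trichlorobenzoic anhydride (not isolated) | C/C=C(/C)C(=O)OC(=O)c1c(Cl)cc(Cl)cc1Cl | intermediate
22 | (3E,6R,7R,8R,10R)-8-angeloyloxy-14,15-bis(tert-butyldimethylsilyloxy)germacra-3,11(13)-dien-12,6-olide | C=C1C(=O)O[C@@H]2C/C(CO[Si](C)(C)C(C)(C)C)=C\CC[C@@H](CO[Si](C)(C)C(C)(C)C)C[C@@H](OC(=O)/C(C)=C\C)[C@@H]12 | intermediate
23 | (3E,6R,7R,8R,10R)-8-angeloyloxy-14,15-dihydroxygermacra-3,11(13)-dien-12,6-olide, CNP0147777.1 | C=C1C(=O)O[C@@H]2C/C(CO)=C\CC[C@@H](CO)C[C@@H](OC(=O)/C(C)=C\C)[C@@H]12 | target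

Total step count: 12. Longest linear sequence: 12 steps.

Steps most likely to fail

Step 6. Oligomerisation may compete with ring closure, the hindered C1 carbanion may react slowly, attack may occur at C4, or the olefin may close with C2 and C5 trans. Fallback: setting out from 12, 1,4-opening of the vinyl oxirane with bromide (LiBr, AcOH, CuBr cat., THF, −20 °C, with copper-mediated allylic equilibration to the primary bromide) should give the (E)-allylic bromide F1, in which the olefin geometry is fixed before ring closure. Intramolecular SN2 alkylation of the bis-sulfone carbanion (Cs2CO3, DMF, high dilution, rt) should then form the same C1–C2 bond and come back to the route at 13.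

Step 3. Self-aldol of the donor, enamine formation from the acceptor, low anti selectivity or lactonisation of the adduct onto O8 before silylation may erode the outcome. Fallback: setting out from 5, the allylboronate F2 (from allylboronic acid pinacol ester and methyl but-3-enoate by cross-metathesis with second-generation Grubbs catalyst RuCl2(=CHPh)(PCy3)(H2IMes), E isomer purified) should add under chiral phosphoric acid catalysis (the TRIP enantiomer that directs attack to the Si face of C8) through a chair transition state to give the anti homoallylic alcohol F3. Silylation (Et3SiOTf, 2,6-lutidine, CH2Cl2, −78 °C) should give the silyl ether F4, and ozonolysis of its vinyl group (O3, CH2Cl2, −78 °C; PPh3) comes back to the route at 8.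

Step 5. The peracid may attack the C2=C3 vinyl group, epoxidise twice, or the vinyl oxirane may open under traces of acid. Fallback: setting out from 10, intercepted before the PPTS treatment, hydroxyl-directed epoxidation (VO(acac)2 cat., tBuOOH, CH2Cl2, 0 °C) uses the C6 hydroxyl, which is homoallylic only to C4=C15, and should give the epoxy alcohol F5. Lactonisation (PPTS cat., CH2Cl2, rt) comes back to the route at 12.

Further compounds
F1 | step 6 | (4S,5R)-5-[(2E)-4-bromo-2-(hydroxymethyl)but-2-en-1-yl]-4-[(1R,3R)-3-[(tert-butyldimethylsilyloxy)methyl]-4,4-bis(phenylsulfonyl)-1-(triethylsilyloxy)butyl]dihydrofuran-2(3H)-one | O=S(=O)(c1ccccc1)C(S(=O)(=O)c1ccccc1)[C@@H](CO[Si](C)(C)C(C)(C)C)C[C@@H](O[Si](CC)(CC)CC)[C@H]2CC(=O)O[C@@H]2C/C(CO)=C\CBr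
F2 | step 3 | methyl (E)-5-(4,4,5,5-tetramethyl-1,3,2-dioxaborolan-2-yl)pent-3-enoate | COC(=O)C/C=C/CB1OC(C)(C)C(C)(C)O1
F3 | step 3 | methyl (3S,4R,6R)-6-[(tert-butyldimethylsilyloxy)methyl]-3-ethenyl-4-hydroxy-7,7-bis(phenylsulfonyl)heptanoate | O=S(=O)(c1ccccc1)C(S(=O)(=O)c1ccccc1)[C@@H](CO[Si](C)(C)C(C)(C)C)C[C@@H](O)[C@@H](CC(=O)OC)C=C
F4 | step 3 | methyl (3S,4R,6R)-6-[(tert-butyldimethylsilyloxy)methyl]-3-ethenyl-7,7-bis(phenylsulfonyl)-4-(triethylsilyloxy)heptanoate | O=S(=O)(c1ccccc1)C(S(=O)(=O)c1ccccc1)[C@@H](CO[Si](C)(C)C(C)(C)C)C[C@@H](O[Si](CC)(CC)CC)[C@@H](CC(=O)OC)C=C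
F5 | step 5 | methyl (3S,4R,6R)-6-[(tert-butyldimethylsilyloxy)methyl]-3-[(1R)-2-(2-ethenyloxiran-2-yl)-1-hydroxyethyl]-7,7-bis(phenylsulfonyl)-4-(triethylsilyloxy)heptanoate (oxirane epimers) | O=S(=O)(c1ccccc1)C(S(=O)(=O)c1ccccc1)[C@@H](CO[Si](C)(C)C(C)(C)C)C[C@@H](O[Si](CC)(CC)CC)[C@@H](CC(=O)OC)[C@H](O)CC2(C=C)CO2
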